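**Assumption:** the SMILES has no stereocentre and no stereogenic double bond, so the target is achiral and "single enantiomer" means the one constitution shown.

## Retrosynthetic overview

1. The ester C–O bond is cut last: Steglich esterification of 19-(furan-2-yl)nonadeca-5,7-diynoic acid with 21-(furan-2-yl)henicosa-14,16-diyn-1-ol.
2. Each conjugated diyne is cut at the sp–sp bond: Cadiot–Chodkiewicz coupling of a furan-bearing terminal alkyne with a furan-free 1-bromoalkyne, so NBS never meets a furan.
3. Key C–C bond (C18–C19 of the acid half, furan to chain): crossed aldol (Claisen–Schmidt) condensation of furfural with 11-hydroxyundecan-2-one. The enone is then reduced to CH2CH2CH2 (H2, then Wolff–Kishner) and the alcohol end is homologated to the alkyne.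
4. The short furyl alkyne comes from furan by lithiation/alkylation and acetylide displacement; the C15 bromoalkynol comes from propargyl THP ether plus dodecyl bromide, then an alkyne zipper.
5. No ring is formed: both furan rings are bought intact (furfural, furan).

## Route

**Step 1**
Reactants: 1 undec-10-en-1-ol
Product: 2 11-hydroxyundecan-2-one
Conditions: PdCl2 (10 mol %), CuCl (1 equiv), O2 (1 atm), DMF/H2O 7:1, rt
Reagents that add atoms: water, O
Why: Tsuji–Wacker oxidation turns the terminal alkene into the methyl ketone with Markovnikov selectivity and tolerates the free primary alcohol.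

**Step 2**
Reactants: 2 11-hydroxyundecan-2-one; 3 furfural (furan-2-carbaldehyde)
Product: 5 (E)-1-(furan-2-yl)-12-hydroxydodec-1-en-3-one, via aldol adduct 4 (not isolated)
Conditions: 10% aq NaOH, EtOH, 0 °C → rt (2 in 1.2-fold excess)
Reagents that add atoms: none
Why: Claisen–Schmidt crossed aldol condensation in which furfural cannot enolise and only the adduct formed at the methyl group dehydrates readily under base, which funnels the reversible aldol equilibria to the linear, furan-conjugated (E)-enone.

**Step 3**
Reactants: 5 (E)-1-(furan-2-yl)-12-hydroxydodec-1-en-3-one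
Product: 6 1-(furan-2-yl)-12-hydroxydodecan-3-one
Conditions: H2 (1 atm), 5% Pd/C, EtOAc, rt, stopped after 1 equiv H2
Reagents that add atoms: none
Why: Catalytic hydrogenation reduces the electron-poor conjugated C=C much faster than the furan ring or the ketone, so stopping at one equivalent gives the saturated ketone.

**Step 4**
Reactants: 6 1-(furan-2-yl)-12-hydroxydodecan-3-one
Product: 8 12-(furan-2-yl)dodecan-1-ol, via hydrazone 7 (not isolated)
Conditions: N2H4·H2O, KOH, diethylene glycol, 130 °C, then 195 °C with removal of water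
Reagents that add atoms: none
Why: Wolff–Kishner (Huang-Minlon) reduction removes the unhindered dialkyl ketone through its hydrazone under strongly basic conditions, which the acid-sensitive 2-alkylfuran and the primary alcohol both survive.

**Step 5**
Reactants: 8 12-(furan-2-yl)dodecan-1-ol
Product: 9 12-(furan-2-yl)dodecanal
Conditions: Dess–Martin periodinane, CH2Cl2, 0 °C → rt
Reagents that add atoms: none
Why: Dess–Martin oxidation stops at the aldehyde under near-neutral conditions that do not attack the electron-rich furan.

**Step 6**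
Reactants: 9 12-(furan-2-yl)dodecanal
Product: 11 13-(furan-2-yl)tridec-1-yne, via diazoalkene 10 (not isolated)
Conditions: Ohira–Bestmann reagent, K2CO3, MeOH, 0 °C → rt
Reagents that add atoms: dimethyl (1-diazo-2-oxopropyl)phosphonate, CC(=O)C(=[N+]=[N-])P(=O)(OC)OC
Why: Ohira–Bestmann (Seyferth–Gilbert) homologation converts the enolisable aldehyde into the terminal alkyne under mild carbonate conditions by loss of N2 from the diazoalkene and 1,2-hydrogen shift.

**Step 7**
Reactants: 12 methyl hex-5-ynoate
Product: 13 methyl 6-bromohex-5-ynoate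
Conditions: NBS, AgNO3 (10 mol %), acetone, rt, dark
Reagents that add atoms: N-bromosuccinimide, O=C1CCC(=O)N1Br
Why: Silver-catalysed electrophilic bromination of the terminal alkyne gives the 1-bromoalkyne, and it is done on the furan-free partner because NBS would attack a furan.

**Step 8**
Reactants: 11 13-(furan-2-yl)tridec-1-yne; 13 methyl 6-bromohex-5-ynoate
Product: 15 methyl 19-(furan-2-yl)nonadeca-5,7-diynoate, via copper(I) acetylide 14 (not isolated)
Conditions: CuCl (10 mol %), NH2OH·HCl (cat.), 30% aq n-BuNH2, Et2O/MeOH, 0 °C, slow addition of 13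
Reagents that add atoms: none
Why: Cadiot–Chodkiewicz coupling joins the copper acetylide of 11 to the bromoalkyne to give only the unsymmetrical diyne, with hydroxylamine keeping copper as Cu(I) to suppress Glaser homocoupling.

**Step 9**
Reactants: 15 methyl 19-(furan-2-yl)nonadeca-5,7-diynoate
Product: 17 19-(furan-2-yl)nonadeca-5,7-diynoic acid, via lithium carboxylate 16 (not isolated)
Conditions: LiOH·H2O, THF/H2O 3:1, rt; then 1 M HCl to pH 3, 0 °C
Reagents that add atoms: lithium hydroxide, [Li+].[OH-]
Why: Saponification of the methyl ester proceeds at room temperature without touching the conjugated diyne or the furan, and the brief cold acidification is mild enough for the 2-alkylfuran.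

**Step 10**
Reactants: 18 furan; 19 1-bromo-4-chlorobutane
Product: 21 2-(4-chlorobutyl)furan, via 2-furyllithium 20 (not isolated)
Conditions: n-BuLi, THF, −20 → 0 °C; then Br(CH2)4Cl, −20 °C → rt
Reagents that add atoms: none
Why: Directed α-lithiation of furan followed by SN2 alkylation, in which the bromide is displaced selectively over the chloride.

**Step 11**
Reactants: 21 2-(4-chlorobutyl)furan
Product: 22 2-(4-iodobutyl)furan
Conditions: NaI, acetone, reflux
Reagents that add atoms: sodium iodide, [Na+].[I-]
Why: Finkelstein halide exchange, driven by precipitation of NaCl, gives the more reactive primary iodide.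

**Step 12**
Reactants: 22 2-(4-iodobutyl)furan
Product: 23 2-(hex-5-yn-1-yl)furan
Conditions: LiC≡CH·H2N(CH2)2NH2, DMSO, 10 °C → rt
Reagents that add atoms: lithium acetylide–ethylenediamine complex, [Li]C#C.NCCN
Why: SN2 alkynylation of an unhindered primary iodide by lithium acetylide in DMSO installs the terminal alkyne directly.

**Step 13**
Reactants: 24 2-(prop-2-yn-1-yloxy)tetrahydro-2H-pyran (racemic); 25 1-bromododecane
Product: 27 2-(pentadec-2-yn-1-yloxy)tetrahydro-2H-pyran, via lithium acetylide 26 (not isolated)
Conditions: n-BuLi, THF, −78 °C; then C12H25Br, DMPU, −78 °C → rt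
Reagents that add atoms: none
Why: Acetylide alkylation (SN2) of a primary bromide in THF/DMPU is a standard, high-yielding way to build internal alkynes.

**Step 14**
Reactants: 27 2-(pentadec-2-yn-1-yloxy)tetrahydro-2H-pyran
Product: 28 pentadec-2-yn-1-ol
Conditions: TsOH·H2O (5 mol %), MeOH, rt
Reagents that add atoms: none
Why: Acid-catalysed transacetalisation to methanol removes the THP group cleanly.

**Step 15**
Reactants: 28 pentadec-2-yn-1-ol
Product: 30 pentadec-14-yn-1-ol, via disodium alkynide-alkoxide 29 (not isolated)
Conditions: NaH (5 equiv), H2N(CH2)3NH2, 70 °C, 1 h; then 28, 55 °C; H2O quench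
Reagents that add atoms: none
Why: Alkyne zipper isomerisation with sodium 3-aminopropylamide walks the triple bond along the chain to the terminus, where irreversible formation of the terminal acetylide drives it.

**Step 16**
Reactants: 30 pentadec-14-yn-1-ol
Product: 31 15-bromopentadec-14-yn-1-ol
Conditions: NBS, AgNO3 (10 mol %), acetone, rt, dark
Reagents that add atoms: N-bromosuccinimide, O=C1CCC(=O)N1Br
Why: Silver-catalysed bromination of the terminal alkyne gives the 1-bromoalkyne and tolerates the free primary alcohol.

**Step 17**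
Reactants: 23 2-(hex-5-yn-1-yl)furan; 31 15-bromopentadec-14-yn-1-ol
Product: 33 21-(furan-2-yl)henicosa-14,16-diyn-1-ol, via copper(I) acetylide 32 (not isolated)
Conditions: CuCl (10 mol %), NH2OH·HCl (cat.), 30% aq n-BuNH2, Et2O/MeOH, 0 °C
Reagents that add atoms: none
Why: Cadiot–Chodkiewicz coupling of the copper acetylide of 23 with the bromoalkyne gives the unsymmetrical conjugated diyne and tolerates the free alcohol and the furan.

**Step 18**
Reactants: 17 19-(furan-2-yl)nonadeca-5,7-diynoic acid; 33 21-(furan-2-yl)henicosa-14,16-diyn-1-ol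
Product: 35 21-(furan-2-yl)henicosa-14,16-diyn-1-yl 19-(furan-2-yl)nonadeca-5,7-diynoate, via O-acylisourea 34 (not isolated)
Conditions: EDC·HCl, DMAP (0.2 equiv), CH2Cl2, 0 °C → rt
Reagents that add atoms: none
Why: Steglich esterification couples the unhindered acid and primary alcohol near 1:1 under neutral conditions that leave the furans and diynes untouched.

## Compound list

1 | undec-10-en-1-ol | C=CCCCCCCCCCO | starting material
2 | 11-hydroxyundecan-2-one | CC(=O)CCCCCCCCCO | intermediate
3 | furfural (furan-2-carbaldehyde) | O=Cc1ccco1 | starting material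
4 | 1-(furan-2-yl)-1,12-dihydroxydodecan-3-one (racemic aldol adduct) | OCCCCCCCCCC(=O)CC(O)c1ccco1 | intermediate (not isolated)
5 | (E)-1-(furan-2-yl)-12-hydroxydodec-1-en-3-one | OCCCCCCCCCC(=O)/C=C/c1ccco1 | intermediate
6 | 1-(furan-2-yl)-12-hydroxydodecan-3-one | OCCCCCCCCCC(=O)CCc1ccco1 | intermediate
7 | hydrazone of 6 | OCCCCCCCCCC(=NN)CCc1ccco1 | intermediate (not isolated)
8 | 12-(furan-2-yl)dodecan-1-ol | OCCCCCCCCCCCCc1ccco1 | intermediate
9 | 12-(furan-2-yl)dodecanal | O=CCCCCCCCCCCCc1ccco1 | intermediate
10 | 2-(13-diazotridec-12-en-1-yl)furan (diazoalkene) | [N-]=[N+]=C=CCCCCCCCCCCCc1ccco1 | intermediate (not isolated)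
11 | 13-(furan-2-yl)tridec-1-yne | C#CCCCCCCCCCCCc1ccco1 | intermediate
12 | methyl hex-5-ynoate | COC(=O)CCCC#C | starting material
13 | methyl 6-bromohex-5-ynoate | COC(=O)CCCC#CBr | intermediate
14 | copper(I) acetylide of 11 | [Cu]C#CCCCCCCCCCCCc1ccco1 | intermediate (not isolated)
15 | methyl 19-(furan-2-yl)nonadeca-5,7-diynoate | COC(=O)CCCC#CC#CCCCCCCCCCCCc1ccco1 | intermediate
16 | lithium 19-(furan-2-yl)nonadeca-5,7-diynoate | [Li+].[O-]C(=O)CCCC#CC#CCCCCCCCCCCCc1ccco1 | intermediate (not isolated)
17 | 19-(furan-2-yl)nonadeca-5,7-diynoic acid | OC(=O)CCCC#CC#CCCCCCCCCCCCc1ccco1 | intermediate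
18 | furan | c1ccoc1 | starting material
19 | 1-bromo-4-chlorobutane | ClCCCCBr | starting material
20 | 2-furyllithium | [Li]c1ccco1 | intermediate (not isolated)
21 | 2-(4-chlorobutyl)furan | ClCCCCc1ccco1 | intermediate
22 | 2-(4-iodobutyl)furan | ICCCCc1ccco1 | intermediate
23 | 2-(hex-5-yn-1-yl)furan | C#CCCCCc1ccco1 | intermediate
24 | 2-(prop-2-yn-1-yloxy)tetrahydro-2H-pyran (racemic) | C#CCOC1CCCCO1 | starting material
25 | 1-bromododecane | CCCCCCCCCCCCBr | starting material
26 | lithium acetylide of 24 | [Li]C#CCOC1CCCCO1 | intermediate (not isolated)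
27 | 2-(pentadec-2-yn-1-yloxy)tetrahydro-2H-pyran (racemic) | CCCCCCCCCCCCC#CCOC1CCCCO1 | intermediate
28 | pentadec-2-yn-1-ol | CCCCCCCCCCCCC#CCO | intermediate
29 | disodium salt (alkynide-alkoxide) of pentadec-14-yn-1-ol | [Na+].[Na+].[C-]#CCCCCCCCCCCCCC[O-] | intermediate (not isolated)
30 | pentadec-14-yn-1-ol | C#CCCCCCCCCCCCCCO | intermediate
31 | 15-bromopentadec-14-yn-1-ol | BrC#CCCCCCCCCCCCCCO | intermediate
32 | copper(I) acetylide of 23 | [Cu]C#CCCCCc1ccco1 | intermediate (not isolated)
33 | 21-(furan-2-yl)henicosa-14,16-diyn-1-ol | OCCCCCCCCCCCCCC#CC#CCCCCc1ccco1 | intermediate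
34 | O-acylisourea from 17 and EDC | CCN=C(NCCCN(C)C)OC(=O)CCCC#CC#CCCCCCCCCCCCc1ccco1 | intermediate (not isolated)
35 | 21-(furan-2-yl)henicosa-14,16-diyn-1-yl 19-(furan-2-yl)nonadeca-5,7-diynoate | O=C(CCCC#CC#CCCCCCCCCCCCc1ccco1)OCCCCCCCCCCCCCC#CC#CCCCCc1ccco1 | target

## Summary

Total step count: 18.
Longest linear sequence: 9 steps (1, 2, 3, 4, 5, 6, 8, 9, 18).

**Three steps most likely to fail**

Step 2 (crossed aldol condensation). The risks are condensation at the CH2 side of the ketone, a second condensation, or Cannizzaro loss of furfural. The fallback is a directed aldol that sets out from 2 and comes back at 5. Compound 2 is silylated (TBSCl, imidazole, DMF) to 11-[(tert-butyldimethylsilyl)oxy]undecan-2-one F1. F1 is deprotonated kinetically at the methyl group with LDA in THF at −78 °C and treated with furfural 3 to give the isolated β-hydroxy ketone 12-[(tert-butyldimethylsilyl)oxy]-1-(furan-2-yl)-1-hydroxydodecan-3-one F2; any minor regioisomer is removed here by chromatography. MsCl/Et3N in CH2Cl2 at 0 °C forms the furfurylic mesylate 12-[(tert-butyldimethylsilyl)oxy]-1-(furan-2-yl)-3-oxododecyl methanesulfonate F3, which is not isolated and eliminates on adding DBU to (E)-12-[(tert-butyldimethylsilyl)oxy]-1-(furan-2-yl)dodec-1-en-3-one F4. TBAF buffered with AcOH in THF then returns enone 5.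

Step 3 (chemoselective hydrogenation). The risk is over-reduction of the furan ring or the ketone. The fallback avoids H2 and metal catalysts altogether; it sets out from 5 and comes back at 8, bypassing 6 and 7. Enone 5 is condensed with TsNHNH2 in EtOH to the tosylhydrazone N'-[1-(furan-2-yl)-12-hydroxydodec-1-en-3-ylidene]-4-methylbenzenesulfonohydrazide F5. Catecholborane (excess, to allow for the free OH) in CHCl3 at 0 °C, then NaOAc·3H2O at reflux, gives the transposed alkene (E)-12-(furan-2-yl)dodec-10-en-1-ol F6 by reduction, sulfinate loss and retro-ene loss of N2. Diimide (TsNHNH2, NaOAc, THF/H2O, reflux), which does not touch furans, saturates the isolated alkene to give 8.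

Step 8 (Cadiot–Chodkiewicz coupling with the lipophilic, precious alkyne 11). The risks are homocoupling of 11 and poor mixing of the long-chain alkyne in aqueous amine. The fallback reverses the roles so that the cheap alkyne can be used in excess; it sets out from 9 and comes back at 15, bypassing 11 and 13. Aldehyde 9 is treated with CBr4/PPh3 (Et3N buffer, CH2Cl2, 0 °C) to give 2-(13,13-dibromotridec-12-en-1-yl)furan F7. Dehydrobromination with TBAF·3H2O in DMF at 60 °C gives 2-(13-bromotridec-12-yn-1-yl)furan F8 without any electrophilic bromine source meeting the furan. F8 is then coupled under the same copper/amine conditions with a three-fold excess of methyl hex-5-ynoate 12 to give 15; the excess 12 and its polar homodimer are easily separated.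

## Further compounds

F1 | step 2 | 11-[(tert-butyldimethylsilyl)oxy]undecan-2-one | CC(=O)CCCCCCCCCO[Si](C)(C)C(C)(C)C
F2 | step 2 | 12-[(tert-butyldimethylsilyl)oxy]-1-(furan-2-yl)-1-hydroxydodecan-3-one (racemic) | CC(C)(C)[Si](C)(C)OCCCCCCCCCC(=O)CC(O)c1ccco1
F3 | step 2 | 12-[(tert-butyldimethylsilyl)oxy]-1-(furan-2-yl)-3-oxododecyl methanesulfonate (racemic, not isolated) | CC(C)(C)[Si](C)(C)OCCCCCCCCCC(=O)CC(OS(C)(=O)=O)c1ccco1
F4 | step 2 | (E)-12-[(tert-butyldimethylsilyl)oxy]-1-(furan-2-yl)dodec-1-en-3-one | CC(C)(C)[Si](C)(C)OCCCCCCCCCC(=O)/C=C/c1ccco1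
F5 | step 3 | N'-[1-(furan-2-yl)-12-hydroxydodec-1-en-3-ylidene]-4-methylbenzenesulfonohydrazide (E-alkene) | Cc1ccc(cc1)S(=O)(=O)NN=C(CCCCCCCCCO)/C=C/c1ccco1
F6 | step 3 | (E)-12-(furan-2-yl)dodec-10-en-1-ol | OCCCCCCCCC/C=C/Cc1ccco1
F7 | step 8 | 2-(13,13-dibromotridec-12-en-1-yl)furan | BrC(Br)=CCCCCCCCCCCCc1ccco1
F8 | step 8 | 2-(13-bromotridec-12-yn-1-yl)furan | BrC#CCCCCCCCCCCCc1ccco1
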